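Ring numbering as in the target name: C1 is the ring carbonyl, C2 carries the butanoyl group, C4 is the quaternary stereocentre and C6 carries the CH2–aryl bridge. The route rests on disconnecting the dienone ring at C1–C6. C1 is introduced as carbon disulfide on the 1,3-diketone carbon (future C2) of an acyclic, enantioenriched triketone; this turns C2 into a fully substituted push–pull alkene, so the acetyl methyl on the quaternary carbon (future C6) is the only productive enolate and closes the carbocycle by addition–elimination at the dithio carbon, hydrolysis then unveiling the acyl-trione. The step exploits the three acyl groups that converge on C2. The aryl half is attached last through an o-quinone methide.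

Key step: step 6

Assumption (chemistry): the lithium aza-enolate of the D-valine tert-butyl ester enamine is taken to be alkylated in PhMe/HMPA on the face that gives (R)-6; if the sense is opposite, THF as solvent or the L-valine ester gives the same compound.

Step 1
Reactants: 1 ethyl 2-methyl-3-oxobutanoate; 2 D-valine tert-butyl ester (free base)
Product: 3 ethyl (2Z)-3-{[(2R)-1-tert-butoxy-3-methyl-1-oxobutan-2-yl]amino}-2-methylbut-2-enoate
Conditions: BF3·OEt2 (cat.), PhMe, reflux, Dean–Stark trap
Reagents that add atoms: none
Why: Acid-catalysed condensation of the primary amine with the ketone of 1 under azeotropic removal of water should give the conjugated, N–H···O=C hydrogen-bonded (Z)-enamino ester (enamine formation), and no stereocentre is created.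

Step 2
Reactants: 3 enamino ester; 4 1-bromo-3-methylbut-2-ene (prenyl bromide)
Product: 6 ethyl (2R)-2-acetyl-2,5-dimethylhex-4-enoate, via alkylated imine 5 (not isolated)
Conditions: LiN(iPr)2 (1.2 equiv), HMPA (1 equiv), PhMe, −78 °C; 4, −78 → −40 °C; then 1 M aq. HCl, THF, 0 °C
Reagents that add atoms: water, O
Why: N-Deprotonation gives a lithium aza-enolate chelated by the valine ester, which is C-alkylated by the allylic bromide (auxiliary-controlled enamine alkylation) on the Re face to set the quaternary centre as (R), and mild acid hydrolysis of imine 5 should release 6 and the recoverable auxiliary without touching the trisubstituted alkene.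

Step 3
Reactants: 6 ethyl (2R)-2-acetyl-2,5-dimethylhex-4-enoate
Product: 7 (2R)-2-acetyl-2,5-dimethylhex-4-enoic acid
Conditions: LiOH (1.5 equiv, 0.3 M), THF/H2O, 0 → 20 °C; then 1 M HCl to pH 3, 0 °C; used at once
Reagents that add atoms: lithium hydroxide, [Li+].[OH-]
Why: Cold dilute hydroxide should saponify the ethyl ester (ester hydrolysis, the ketonic mode of acetoacetic ester cleavage) faster than it cleaves the acetyl group, the quaternary centre cannot epimerise, and the β-keto acid is kept cold to avoid decarboxylation.

Step 4
Reactants: 7 (2R)-2-acetyl-2,5-dimethylhex-4-enoic acid; 8 pentan-2-one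
Product: 10 (3R)-3-methyl-3-(3-methylbut-2-en-1-yl)nonane-2,4,6-trione, via acid chloride 9 (not isolated)
Conditions: 7, Me2C=C(Cl)NMe2 (1.1 equiv), CH2Cl2, 0 °C; solution added to 8 (2.2 equiv)/LiN(iPr)2 (2.2 equiv), THF, −78 °C
Reagents that add atoms: none
Why: The α-chloroenamine converts the acid into acid chloride 9 under neutral conditions, and the kinetic methyl enolate of 8 is C-acylated by it (enolate acylation, a crossed Claisen-type condensation) while the second equivalent of enolate deprotonates the 1,3-diketone as it forms; 9 has no α-hydrogen, so the stereocentre is untouched.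

Step 5
Reactants: 10 (3R)-3-methyl-3-(3-methylbut-2-en-1-yl)nonane-2,4,6-trione
Product: 12 (3R)-5-[bis(methylsulfanyl)methylidene]-3-methyl-3-(3-methylbut-2-en-1-yl)nonane-2,4,6-trione, via ene-1,1-dithiolate 11 (not isolated)
Conditions: K2CO3 (3 equiv), CS2 (1.5 equiv), DMF, 0 → 20 °C; then MeI (2.2 equiv), 20 °C
Reagents that add atoms: carbon disulfide, S=C=S; iodomethane, CI
Why: Only the 1,3-diketone CH2 is acidic enough for K2CO3, so it adds to CS2 and the ene-dithiolate 11 is S-methylated twice (standard α-oxoketene dithioacetal formation), which installs the future ring carbonyl carbon C1 and removes the acidic hydrogen of future C2.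

Step 6
Reactants: 12 (3R)-5-[bis(methylsulfanyl)methylidene]-3-methyl-3-(3-methylbut-2-en-1-yl)nonane-2,4,6-trione
Product: 14 (4R)-2-butanoyl-3,5-dihydroxy-4-methyl-4-(3-methylbut-2-en-1-yl)cyclohexa-2,5-dien-1-one, via cyclic vinylogous thioester 13 (not isolated)
Conditions: KN(SiMe3)2 (1.3 equiv), THF, −78 → 20 °C; then 2 M aq. KOH, 50 °C; then 1 M HCl, 0 °C
Reagents that add atoms: potassium hydroxide, [K+].[OH-]
Why: KN(SiMe3)2 deprotonates the acetyl methyl (future C6), the only position whose enolate can cyclise because future C2 is a fully substituted alkene carbon, and the enolate carbon adds to the bis(methylsulfanyl) carbon (future C1) and expels methanethiolate to give 13; hydroxide then replaces the remaining methylsulfanyl group of this doubly acyl-activated vinylogous thioester, which unveils the C1 oxygen of 14. The closest known reaction type is the base-mediated addition–elimination (vinylic substitution) of ketone enolates at the dithio carbon of acceptor-substituted ketene dithioacetals, used here intramolecularly as a Dieckmann-type closure in which CS2 stands for the ester carbonyl. The six-membered carbocycle is closed by C6–C1 bond formation in a 6-endo-trig mode with respect to the C2=C1 acceptor, the enolate double bond C5=C6 lying inside the ring (enolendo). No new stereocentre is formed: C4, set in step 2, has no α-hydrogen and cannot epimerise, and it stays stereogenic because C2 carries the butanoyl group while C6 does not. The step needs carbon- rather than oxygen-attack of the ambident enolate and closure at C1 rather than aldol addition to the butanoyl or C3 carbonyl; the soft dithio-substituted carbon favours C-attack of the potassium enolate, aldol adducts can revert, and loss of thiolate followed by deprotonation of 13 makes the C–C closure the irreversible sink.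

Step 7
Reactants: 15 2-methylbenzene-1,3,5-triol; 16 butanoyl chloride
Product: 17 1-(2,4,6-trihydroxy-3-methylphenyl)butan-1-one
Conditions: AlCl3 (3 equiv), PhNO2/CH2Cl2, 0 → 40 °C; aq. HCl work-up
Reagents that add atoms: none
Why: Friedel–Crafts acylation of the electron-rich triol, whose two free ring positions are equivalent, should stop after one acylation because the AlCl3-complexed aryl ketone is deactivated.

Step 8
Reactants: 17 1-(2,4,6-trihydroxy-3-methylphenyl)butan-1-one
Product: 18 1-(2,6-dihydroxy-4-methoxy-3-methylphenyl)butan-1-one
Conditions: Me2SO4 (1.0 equiv), K2CO3 (1.0 equiv), acetone, 20 °C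
Reagents that add atoms: dimethyl sulfate, COS(=O)(=O)OC
Why: O-Methylation (Williamson-type) with one equivalent of reagent should select the 4-OH, para to the ketone, because it is the most acidic hydroxyl and is not deactivated by chelation to the carbonyl as the two ortho hydroxyls are.

Step 9
Reactants: 18 1-(2,6-dihydroxy-4-methoxy-3-methylphenyl)butan-1-one
Product: 19 1-{3-[(dimethylamino)methyl]-2,6-dihydroxy-4-methoxy-5-methylphenyl}butan-1-one
Conditions: Me2N=CH2 I (1.1 equiv), K2CO3 (1.1 equiv), MeCN, 0 → 20 °C
Reagents that add atoms: dimethyl(methylidene)ammonium iodide, C[N+](C)=C.[I-]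
Why: Phenol Mannich reaction (aminomethylation by a preformed iminium salt) can only occur at the single free ring position, which is ortho to a hydroxyl and to the methoxy group.

Step 10
Reactants: 14 (4R)-2-butanoyl-3,5-dihydroxy-4-methyl-4-(3-methylbut-2-en-1-yl)cyclohexa-2,5-dien-1-one; 19 Mannich base
Product: 21 (4R)-2-butanoyl-6-[(3-butanoyl-2,4-dihydroxy-6-methoxy-5-methylphenyl)methyl]-3,5-dihydroxy-4-methyl-4-(3-methylbut-2-en-1-yl)cyclohexa-2,5-dien-1-one, via o-quinone methide 20 (not isolated)
Conditions: 1,4-dioxane, 90 °C, N2
Reagents that add atoms: none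
Why: Thermal loss of dimethylamine from the ortho-hydroxybenzylamine, assisted by the acidic trione, should give o-quinone methide 20, which is trapped at its exocyclic carbon by the only nucleophilic carbon of 14, C6 (Michael addition to an o-quinone methide with rearomatisation), and no stereocentre is formed or touched.

Compound list
1 | ethyl 2-methyl-3-oxobutanoate | CCOC(=O)C(C)C(C)=O | starting material
2 | D-valine tert-butyl ester, (R) | CC(C)[C@@H](N)C(=O)OC(C)(C)C | starting material
3 | ethyl (2Z)-3-{[(2R)-1-tert-butoxy-3-methyl-1-oxobutan-2-yl]amino}-2-methylbut-2-enoate | CCOC(=O)/C(C)=C(/C)N[C@H](C(C)C)C(=O)OC(C)(C)C | intermediate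
4 | 1-bromo-3-methylbut-2-ene (prenyl bromide) | CC(C)=CCBr | starting material
5 | ethyl (2R)-3-{[(2R)-1-tert-butoxy-3-methyl-1-oxobutan-2-yl]imino}-2-methyl-2-(3-methylbut-2-en-1-yl)butanoate | CCOC(=O)[C@](C)(CC=C(C)C)C(C)=N[C@H](C(C)C)C(=O)OC(C)(C)C | intermediate (not isolated)
6 | ethyl (2R)-2-acetyl-2,5-dimethylhex-4-enoate | CCOC(=O)[C@](C)(CC=C(C)C)C(C)=O | intermediate
7 | (2R)-2-acetyl-2,5-dimethylhex-4-enoic acid | OC(=O)[C@](C)(CC=C(C)C)C(C)=O | intermediate
8 | pentan-2-one | CCCC(C)=O | starting material
9 | (2R)-2-acetyl-2,5-dimethylhex-4-enoyl chloride | ClC(=O)[C@](C)(CC=C(C)C)C(C)=O | intermediate (not isolated)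
10 | (3R)-3-methyl-3-(3-methylbut-2-en-1-yl)nonane-2,4,6-trione | CCCC(=O)CC(=O)[C@](C)(CC=C(C)C)C(C)=O | intermediate
11 | dipotassium ene-1,1-dithiolate of 10, (3R)-5-(disulfidomethylidene)-3-methyl-3-(3-methylbut-2-en-1-yl)nonane-2,4,6-trione | CCCC(=O)C(=C([S-])[S-])C(=O)[C@](C)(CC=C(C)C)C(C)=O.[K+].[K+] | intermediate (not isolated)
12 | (3R)-5-[bis(methylsulfanyl)methylidene]-3-methyl-3-(3-methylbut-2-en-1-yl)nonane-2,4,6-trione | CCCC(=O)C(=C(SC)SC)C(=O)[C@](C)(CC=C(C)C)C(C)=O | intermediate
13 | (6R)-2-butanoyl-6-methyl-6-(3-methylbut-2-en-1-yl)-3-(methylsulfanyl)cyclohex-2-ene-1,5-dione | CCCC(=O)C1=C(SC)CC(=O)[C@@](C)(CC=C(C)C)C1=O | intermediate (not isolated)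
14 | (4R)-2-butanoyl-3,5-dihydroxy-4-methyl-4-(3-methylbut-2-en-1-yl)cyclohexa-2,5-dien-1-one | CCCC(=O)C1=C(O)[C@](C)(CC=C(C)C)C(O)=CC1=O | intermediate
15 | 2-methylbenzene-1,3,5-triol | Cc1c(O)cc(O)cc1O | starting material
16 | butanoyl chloride | CCCC(Cl)=O | starting material
17 | 1-(2,4,6-trihydroxy-3-methylphenyl)butan-1-one | CCCC(=O)c1c(O)cc(O)c(C)c1O | intermediate
18 | 1-(2,6-dihydroxy-4-methoxy-3-methylphenyl)butan-1-one | CCCC(=O)c1c(O)cc(OC)c(C)c1O | intermediate
19 | 1-{3-[(dimethylamino)methyl]-2,6-dihydroxy-4-methoxy-5-methylphenyl}butan-1-one | CCCC(=O)c1c(O)c(CN(C)C)c(OC)c(C)c1O | intermediate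
20 | 2-butanoyl-3-hydroxy-5-methoxy-4-methyl-6-methylidenecyclohexa-2,4-dien-1-one (o-quinone methide) | CCCC(=O)C1=C(O)C(C)=C(OC)C(=C)C1=O | intermediate (not isolated)
21 | (4R)-2-butanoyl-6-[(3-butanoyl-2,4-dihydroxy-6-methoxy-5-methylphenyl)methyl]-3,5-dihydroxy-4-methyl-4-(3-methylbut-2-en-1-yl)cyclohexa-2,5-dien-1-one | CCCC(=O)C1=C(O)[C@](C)(CC=C(C)C)C(O)=C(Cc2c(O)c(C(=O)CCC)c(O)c(C)c2OC)C1=O | target

Total step count: 10. Longest linear sequence: 7 steps (steps 1–6 and 10).

Steps most likely to fail

1. Step 6 (key step). The enolate may close through oxygen instead of carbon, giving a pyranone-type ring. It may also be held up in reversible aldol adducts with the butanoyl or C3 carbonyl, and hydrolysis of the second methylsulfanyl group may be slow once the ring is deprotonated. The fallback sets out from 12 and removes the ambident enolate. Deprotonation in the presence of Me3SiCl (KN(SiMe3)2, Me3SiCl, THF, −78 °C) should give the trimethylsilyl enol ether of the acetyl group, F1. TiCl4 in CH2Cl2 at −78 °C should then trigger an intramolecular Mukaiyama–Michael addition–elimination, in which only the enol ether carbon can bond to the dithio carbon. This gives 13, where the fallback comes back to the route; the aqueous KOH stage of step 6 then leads to 14.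

2. Step 3. Hydroxide may attack the acetyl ketone and cleave it by a retro-Claisen pathway instead of saponifying the hindered ester, and the β-keto acid may decarboxylate during isolation. The fallback sets out from 6 and takes the ketone out of play during the hydrolysis. NaBH4 in EtOH at 0 °C should reduce the ketone to the hydroxy ester F2 (both carbinol epimers are carried on). LiOH in MeOH/H2O at 60 °C should then give the hydroxy acid F3, which can be heated without risk. Oxidation with Dess–Martin periodinane in CH2Cl2 at 0 °C restores the ketone and gives 7, where the fallback comes back to the route.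

3. Step 10. The methylene bridge may exchange by retro-Michael fragmentation and re-addition under the thermal, amine-containing conditions, which would give symmetrical dimers, and the quinone methide may be consumed by a second molecule of the Mannich base. The fallback sets out from 18 and 14 and forms the bridge by reductive alkylation. Vilsmeier–Haack formylation of 18 (POCl3, DMF; aq. NaOAc) at its single free position should give 3-butanoyl-2,4-dihydroxy-6-methoxy-5-methylbenzaldehyde F4. Knoevenagel condensation of this aldehyde with 14 (L-proline cat., CH2Cl2, 20 °C) should give the alkylidene trione F5. A Hantzsch ester present in the same flask reduces F5 by transfer hydrogenation as it forms, giving 21, where the fallback comes back to the route.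

Further compounds
F1 | step 6 | (3R)-5-[bis(methylsulfanyl)methylidene]-3-methyl-3-(3-methylbut-2-en-1-yl)-2-[(trimethylsilyl)oxy]non-1-ene-4,6-dione | CCCC(=O)C(=C(SC)SC)C(=O)[C@](C)(CC=C(C)C)C(=C)O[Si](C)(C)C
F2 | step 3 | ethyl (2R)-2-(1-hydroxyethyl)-2,5-dimethylhex-4-enoate (carbinol epimers) | CCOC(=O)[C@](C)(CC=C(C)C)C(C)O
F3 | step 3 | (2R)-2-(1-hydroxyethyl)-2,5-dimethylhex-4-enoic acid (carbinol epimers) | OC(=O)[C@](C)(CC=C(C)C)C(C)O
F4 | step 10 | 3-butanoyl-2,4-dihydroxy-6-methoxy-5-methylbenzaldehyde | CCCC(=O)c1c(O)c(C=O)c(OC)c(C)c1O
F5 | step 10 | 2-butanoyl-6-[(3-butanoyl-2,4-dihydroxy-6-methoxy-5-methylphenyl)methylidene]-3-hydroxy-4-methyl-4-(3-methylbut-2-en-1-yl)cyclohex-2-ene-1,5-dione, quaternary centre as in 14 | CCCC(=O)C1=C(O)[C@](C)(CC=C(C)C)C(=O)C(=Cc2c(O)c(C(=O)CCC)c(O)c(C)c2OC)C1=O
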